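**Plan**
- Retrosynthetic cuts, in order: the acetate at C-2 (back to the C-2 ketone of a bicyclo[3.2.1]oct-3-ene-2,8-dione); C-4 out of the six-membered ring (bonds C-4–C-5 and C-3=C-4, one carbon from trimethyl orthoformate); the cyclopentanone at C-8–C-1 together with the C-7–aryl bond; the C-7=C-1 enone (aldol condensation with 1,3-dimethoxyacetone); the C-5–allyl bond.
- Forward: methylsuccinate half ester → butyrolactone → trans allylation → amide aldehyde → open-chain 2-methoxy enone; aryl cuprate addition at C-7 with closure of the five-membered ring by the C-8–C-1 bond; orthoformate bridging closes the six-membered ring; reduction at C-2 and Mitsunobu acetate.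
- Enabling feature: in the cyclopentanone ring C-1/C-7/C-6/C-5/C-8 the C-8 carbonyl and the C-2 oxygen are 1,3-related through the methoxy-bearing C-1, and the aryl-bearing C-7 is β to C-2. At the C-2 ketone level C-1 is therefore an enolate carbon, made regiospecifically by aryl addition to a C-7=C-1 enone and trapped by an acyl group at C-8.
- Stereochemistry: C-6 from the chiral pool; C-5 by trans alkylation of the lactone (and cis bridging); C-7 and C-1 by allylic 1,3-strain in the key step; C-2 by exo-face hydride delivery followed by Mitsunobu inversion.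

Key step: step 6

Remark: locants are those of the bicyclo[3.2.1]octane skeleton of the target (C-1 methoxy bridgehead, C-2 acetoxy carbon, C-3=C-4 enol ether, C-5 allyl bridgehead, C-6 methyl, C-7 aryl, C-8 ketone bridge); exo means the side of C-8.
Assumption: (S)-2-methylsuccinic acid 4-methyl ester is taken as a commercial chiral-pool compound.
Assumption: kinetic hydride addition to the C-2 ketone of 20 is taken to occur from the exo face, so the acetate is introduced with inversion.

Step 1
Reactants: 1 (2S)-4-methoxy-2-methyl-4-oxobutanoic acid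
Product: 3 (4S)-4-methyloxolan-2-one, via methyl (3S)-4-hydroxy-3-methylbutanoate 2 (not isolated)
Conditions: BH3·SMe2, THF, 0 → 20 °C; MeOH quench; then TsOH (cat.), toluene, 60 °C
Reagents that add atoms: none
Why: Borane reduces the free carboxylic acid much faster than the methyl ester, and the γ-hydroxy ester 2 lactonises under acid with loss of methanol (chemoselective borane reduction, lactonisation); the stereocentre is not enolisable and is kept.

Step 2
Reactants: 3 (4S)-4-methyloxolan-2-one; 4 allyl bromide
Product: 5 (3S,4S)-4-methyl-3-(prop-2-en-1-yl)oxolan-2-one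
Conditions: LiN(iPr)2, THF, −78 °C; then 4, −78 → −40 °C
Reagents that add atoms: none
Why: The lithium enolate of a 4-substituted butyrolactone should be alkylated anti to the 4-methyl group, so the allyl group enters trans (enolate alkylation with 1,2-induction).

Step 3
Reactants: 5 (3S,4S)-4-methyl-3-(prop-2-en-1-yl)oxolan-2-one
Product: 6 (2S,3S)-4-hydroxy-N-methoxy-N,3-dimethyl-2-(prop-2-en-1-yl)butanamide
Conditions: Me(MeO)NH·HCl, AlMe3, CH2Cl2, 0 → 20 °C; aqueous potassium sodium tartrate
Reagents that add atoms: N,O-dimethylhydroxylamine hydrochloride, CNOC.Cl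
Why: The aluminium amide formed in the flask should open the lactone to the γ-hydroxy N-methoxy-N-methylamide without touching either stereocentre (aminolysis of a lactone with an aluminium amide).

Step 4
Reactants: 6 (2S,3S)-4-hydroxy-N-methoxy-N,3-dimethyl-2-(prop-2-en-1-yl)butanamide
Product: 7 (2S,3S)-N-methoxy-N,3-dimethyl-4-oxo-2-(prop-2-en-1-yl)butanamide
Conditions: DMP (triacetoxyperiodinane), NaHCO3, CH2Cl2, 0 → 20 °C
Reagents that add atoms: none
Why: Buffered periodinane oxidation should give the aldehyde without epimerising the α-methyl centre, and the aldehyde is used at once (Dess–Martin oxidation).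

Step 5
Reactants: 7 (2S,3S)-N-methoxy-N,3-dimethyl-4-oxo-2-(prop-2-en-1-yl)butanamide; 8 1,3-dimethoxypropan-2-one
Product: 11 (2S,3R,4Z)-N,5,7-trimethoxy-N,3-dimethyl-6-oxo-2-(prop-2-en-1-yl)hept-4-enamide, via lithium aldolate 9 (not isolated), via aldol mesylate 10 (not isolated)
Conditions: 8, LiN(iPr)2, THF, −78 °C; then 7, −78 °C; then MeSO2Cl, Et3N, −78 → 20 °C
Reagents that add atoms: methanesulfonyl chloride, CS(=O)(=O)Cl (its atoms are held only in 10)
Why: The deprotonated symmetric ketone 8 (no regiochemical issue) should add to the aldehyde at −78 °C faster than to the amide (aldol addition), and mesylation with E1cB elimination should give the conjugated 2-methoxy enone as the more stable Z isomer; the two new centres of 9 and 10 are removed again.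

Step 6
Reactants: 11 (2S,3R,4Z)-N,5,7-trimethoxy-N,3-dimethyl-6-oxo-2-(prop-2-en-1-yl)hept-4-enamide; 12 (3,4-dimethoxyphenyl)magnesium bromide
Product: 15 (2R,3S,4R,5S)-3-(3,4-dimethoxyphenyl)-2-methoxy-2-(methoxyacetyl)-4-methyl-5-(prop-2-en-1-yl)cyclopentan-1-one, via magnesium enolate 13 (not isolated), via tetrahedral magnesium adduct 14 (not isolated)
Conditions: 12 (2.2 equiv), CuBr·SMe2 (1.1 equiv), THF, −40 °C; then 11, −78 → 20 °C; aqueous NH4Cl
Reagents that add atoms: none
Why: The diarylcuprate formed from 12 and CuBr·SMe2 transfers one aryl group to C-7 of the 2-methoxy enone, and the magnesium enolate 13, nucleophilic at the methoxy-bearing C-1, then attacks the tethered amide carbonyl C-8 to give the chelated tetrahedral adduct 14, which collapses to the ketone only on work-up. The closest known reaction type is organocopper conjugate addition with trapping of the enolate by an internal acyl group (Michael–Dieckmann sequence), together with the acylation of ketone enolates by N-methoxy-N-methylamides. The cyclopentanone ring is closed in the 5-exo-trig mode with the enolate double bond outside the new ring. C-7 is controlled by allylic 1,3-strain in the Z-enone: the C-6 hydrogen lies in the alkene plane beside the methoxy group, so the cuprate adds anti to the large C-5 branch and the aryl group ends trans to the C-6 methyl group. C-1 is controlled by allylic 1,3-strain in the enolate: the C-7 hydrogen eclipses the enolate double bond, so the C-8–C-1 bond forms with the methoxyacetyl group trans and the methoxy group cis to the aryl group. The step needs 1,4-addition without attack on the amide or loss of the enolate, which the cuprate (inert to amides and ketones at low temperature), the aprotic medium and the stable chelate 14 (no second addition, no retro-Claisen cleavage) should secure.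

Step 7
Reactants: 15 (2R,3S,4R,5S)-3-(3,4-dimethoxyphenyl)-2-methoxy-2-(methoxyacetyl)-4-methyl-5-(prop-2-en-1-yl)cyclopentan-1-one
Product: 16 bis(trimethylsilyl enol ether) of 15 (ring enol ether C-8=C-5 and side-chain enol ether C-2=C-3)
Conditions: Me3SiOTf, Et3N, CH2Cl2, 0 °C
Reagents that add atoms: trimethylsilyl trifluoromethanesulfonate, C[Si](C)(C)OS(=O)(=O)C(F)(F)F
Why: Each ketone of 15 can enolise in one direction only, because C-1 is quaternary, so soft enolisation should give a single bis(silyl enol ether) (silyl enol ether formation).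

Step 8
Reactants: 16 bis(trimethylsilyl enol ether) of 15; 17 trimethyl orthoformate
Product: 20 (1R,5S,6R,7S)-7-(3,4-dimethoxyphenyl)-1,3-dimethoxy-6-methyl-5-(prop-2-en-1-yl)bicyclo[3.2.1]oct-3-ene-2,8-dione, via keto acetal 18 (not isolated), via bridged methoxy diketone 19 (not isolated)
Conditions: 17, Me3SiOTf (cat.), CH2Cl2 (dilute), −78 → 0 °C; then DBU, 20 °C
Reagents that add atoms: none
Why: Me3SiOTf ionises the orthoformate to the dimethoxycarbenium ion, which the less hindered enol ether carbon C-3 attacks; the acetal 18 ionises in turn and the ring enol ether carbon C-5 closes the six-membered ring on the only face the C-1 side chain can reach, which fixes C-5, and DBU eliminates methanol from 19 (Mukaiyama-type additions to an orthoester and to an acetal, then E1cB elimination); bond formation through the silyl enol ether carbon avoids closure through the C-8 oxygen.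

Step 9
Reactants: 20 (1R,5S,6R,7S)-7-(3,4-dimethoxyphenyl)-1,3-dimethoxy-6-methyl-5-(prop-2-en-1-yl)bicyclo[3.2.1]oct-3-ene-2,8-dione
Product: 21 (1S,2R,5S,6R,7S)-7-(3,4-dimethoxyphenyl)-2-hydroxy-1,3-dimethoxy-6-methyl-5-(prop-2-en-1-yl)bicyclo[3.2.1]oct-3-en-8-one
Conditions: NaBH4, CeCl3·7H2O, MeOH, −78 °C
Reagents that add atoms: none
Why: Under Luche conditions the conjugated C-2 ketone should be reduced 1,2 in preference to the C-8 ketone, which is flanked by two fully substituted bridgeheads, and hydride should add from the open exo face because the other face is screened by the endo hydrogen on C-7, which places the hydroxyl group on the side of the C-6/C-7 bridge.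

Step 10
Reactants: 21 (1S,2R,5S,6R,7S)-7-(3,4-dimethoxyphenyl)-2-hydroxy-1,3-dimethoxy-6-methyl-5-(prop-2-en-1-yl)bicyclo[3.2.1]oct-3-en-8-one
Product: 22 (1S,2S,5S,6R,7S)-7-(3,4-dimethoxyphenyl)-1,3-dimethoxy-6-methyl-8-oxo-5-(prop-2-en-1-yl)bicyclo[3.2.1]oct-3-en-2-yl acetate
Conditions: AcOH, PPh3, diisopropyl azodicarboxylate, toluene, 0 → 20 °C
Reagents that add atoms: acetic acid, CC(=O)O
Why: Mitsunobu esterification with acetic acid should invert C-2, the acetate entering from the unhindered exo face, to give the 2S acetate of the target; any allyl cation formed by ionisation would be captured from the same face.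

**Compound list**
1 | (2S)-4-methoxy-2-methyl-4-oxobutanoic acid [(S)-2-methylsuccinic acid 4-methyl ester] | COC(=O)C[C@H](C)C(=O)O | starting material
2 | methyl (3S)-4-hydroxy-3-methylbutanoate | COC(=O)C[C@H](C)CO | intermediate
3 | (4S)-4-methyloxolan-2-one | O=C1C[C@H](C)CO1 | intermediate
4 | 3-bromoprop-1-ene (allyl bromide) | C=CCBr | starting material
5 | (3S,4S)-4-methyl-3-(prop-2-en-1-yl)oxolan-2-one | C=CC[C@H]1[C@H](C)COC1=O | intermediate
6 | (2S,3S)-4-hydroxy-N-methoxy-N,3-dimethyl-2-(prop-2-en-1-yl)butanamide | C=CC[C@@H]([C@H](C)CO)C(=O)N(C)OC | intermediate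
7 | (2S,3S)-N-methoxy-N,3-dimethyl-4-oxo-2-(prop-2-en-1-yl)butanamide | C=CC[C@@H]([C@H](C)C=O)C(=O)N(C)OC | intermediate
8 | 1,3-dimethoxypropan-2-one | COCC(=O)COC | starting material
9 | lithium (2S,3S)-N,5,7-trimethoxy-N,3-dimethyl-1,6-dioxo-2-(prop-2-en-1-yl)heptan-4-olate amide aldolate (mixture at C-4 and C-5) | C=CC[C@@H]([C@H](C)C([O-])C(OC)C(=O)COC)C(=O)N(C)OC.[Li+] | intermediate
10 | (2S,3S)-N,5,7-trimethoxy-N,3-dimethyl-4-(methanesulfonyloxy)-6-oxo-2-(prop-2-en-1-yl)heptanamide (mixture at C-4 and C-5) | C=CC[C@@H]([C@H](C)C(OS(C)(=O)=O)C(OC)C(=O)COC)C(=O)N(C)OC | intermediate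
11 | (2S,3R,4Z)-N,5,7-trimethoxy-N,3-dimethyl-6-oxo-2-(prop-2-en-1-yl)hept-4-enamide | C=CC[C@@H]([C@H](C)/C=C(\OC)C(=O)COC)C(=O)N(C)OC | intermediate
12 | (3,4-dimethoxyphenyl)magnesium bromide | COc1ccc([Mg]Br)cc1OC | starting material
13 | bromomagnesium C-5=C-6 enolate of (2S,3R,4S)-4-(3,4-dimethoxyphenyl)-N,5,7-trimethoxy-N,3-dimethyl-6-oxo-2-(prop-2-en-1-yl)heptanamide | C=CC[C@@H]([C@H](C)[C@@H](c1ccc(OC)c(OC)c1)C(OC)=C(O[Mg]Br)COC)C(=O)N(C)OC | intermediate
14 | bromomagnesium alkoxide of the cyclic hemiaminal at C-8 (1-[methoxy(methyl)amino]cyclopentan-1-olate with the ring substituents of 15) | C=CC[C@@H]1C(O[Mg]Br)(N(C)OC)[C@@](OC)(C(=O)COC)[C@H](c2ccc(OC)c(OC)c2)[C@H]1C | intermediate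
15 | (2R,3S,4R,5S)-3-(3,4-dimethoxyphenyl)-2-methoxy-2-(methoxyacetyl)-4-methyl-5-(prop-2-en-1-yl)cyclopentan-1-one | C=CC[C@@H]1C(=O)[C@@](OC)(C(=O)COC)[C@H](c2ccc(OC)c(OC)c2)[C@H]1C | intermediate
16 | trimethyl{[(3R,4S,5R)-4-(3,4-dimethoxyphenyl)-3-methoxy-3-[2-methoxy-1-(trimethylsilyloxy)ethenyl]-5-methyl-2-(prop-2-en-1-yl)cyclopent-1-en-1-yl]oxy}silane | C=CCC1=C(O[Si](C)(C)C)[C@@](OC)(C(O[Si](C)(C)C)=COC)[C@H](c2ccc(OC)c(OC)c2)[C@H]1C | intermediate
17 | trimethoxymethane (trimethyl orthoformate) | COC(OC)OC | starting material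
18 | ring silyl enol ether of 15 carrying a 2,3,3-trimethoxypropanoyl group at C-1 (mixture at the new centre) | C=CCC1=C(O[Si](C)(C)C)[C@@](OC)(C(=O)C(OC)C(OC)OC)[C@H](c2ccc(OC)c(OC)c2)[C@H]1C | intermediate
19 | 7-(3,4-dimethoxyphenyl)-1,3,4-trimethoxy-6-methyl-5-(prop-2-en-1-yl)bicyclo[3.2.1]octane-2,8-dione (C-1, C-5, C-6, C-7 as in 20; mixture at C-3 and C-4) | C=CC[C@]12C(OC)C(OC)C(=O)[C@](OC)(C1=O)[C@H](c1ccc(OC)c(OC)c1)[C@H]2C | intermediate
20 | (1R,5S,6R,7S)-7-(3,4-dimethoxyphenyl)-1,3-dimethoxy-6-methyl-5-(prop-2-en-1-yl)bicyclo[3.2.1]oct-3-ene-2,8-dione | C=CC[C@]12C=C(OC)C(=O)[C@](OC)(C1=O)[C@H](c1ccc(OC)c(OC)c1)[C@H]2C | intermediate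
21 | (1S,2R,5S,6R,7S)-7-(3,4-dimethoxyphenyl)-2-hydroxy-1,3-dimethoxy-6-methyl-5-(prop-2-en-1-yl)bicyclo[3.2.1]oct-3-en-8-one | C=CC[C@]12C=C(OC)[C@@H](O)[C@](OC)(C1=O)[C@H](c1ccc(OC)c(OC)c1)[C@H]2C | intermediate
22 | (1S,2S,5S,6R,7S)-7-(3,4-dimethoxyphenyl)-1,3-dimethoxy-6-methyl-8-oxo-5-(prop-2-en-1-yl)bicyclo[3.2.1]oct-3-en-2-yl acetate | C=CC[C@]12C=C(OC)[C@H](OC(C)=O)[C@](OC)(C1=O)[C@H](c1ccc(OC)c(OC)c1)[C@H]2C | target

**Totals**
Total step count: 10. Longest linear sequence: 10 steps (1 → 22).

**Steps most likely to fail**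

Step 6. The cuprate may add sluggishly to the electron-rich 2-methoxy enone. The enolate may be lost by proton transfer before it closes the ring. Coordination of the reagent to the amide may erode facial selectivity at C-7. Fallback, from 11: the two events are separated. Copper-catalysed addition of 12 in the presence of Me3SiCl (CuBr·SMe2 cat., THF, −78 °C) should give the trimethylsilyl enol ether F1. Dilute acid then releases the open-chain β-aryl ketone F2. KOtBu in THF at 0 °C equilibrates the ketone enolates, of which only the C-1 enolate can close the five-membered ring onto the amide, and the route is rejoined at 15.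

Step 8. Intermolecular acetal transfer may lead to oligomers, and the oxocarbenium ion may be captured by the C-8 oxygen or the aryl ring instead of C-5. Fallback, from 15: tert-butoxybis(dimethylamino)methane (toluene, 60 °C) should condense at the only methylene group to give the enaminone F3. CF3CO2H in CH2Cl2 then lets the C-8 enol add to the protonated enaminone with loss of dimethylamine (intramolecular Mannich-type condensation), which comes back to the route at 20.

Step 10. Displacement at C-2 next to the quaternary C-1 may be too slow, or may proceed with retention or allylic transposition. Fallback, from 21: MeSO2Cl and Et3N give the C-2 mesylate F4. Buffered acetolysis (AcOH, NaOAc, 50 °C) should then proceed by ionisation to the 2-methoxyallyl cation, with acetate captured at C-2 on the exo face (C-4 is neopentylic), which comes back to the route at 22.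

**Further compounds**
F1 | step 6 | (2S,3R,4S)-4-(3,4-dimethoxyphenyl)-N,5,7-trimethoxy-N,3-dimethyl-2-(prop-2-en-1-yl)-6-(trimethylsilyloxy)hept-5-enamide | C=CC[C@@H]([C@H](C)[C@@H](c1ccc(OC)c(OC)c1)C(OC)=C(O[Si](C)(C)C)COC)C(=O)N(C)OC
F2 | step 6 | (2S,3R,4S)-4-(3,4-dimethoxyphenyl)-N,5,7-trimethoxy-N,3-dimethyl-6-oxo-2-(prop-2-en-1-yl)heptanamide (mixture at C-5) | C=CC[C@@H]([C@H](C)[C@@H](c1ccc(OC)c(OC)c1)C(OC)C(=O)COC)C(=O)N(C)OC
F3 | step 8 | (2R,3S,4R,5S)-2-[3-(dimethylamino)-2-methoxyprop-2-enoyl]-3-(3,4-dimethoxyphenyl)-2-methoxy-4-methyl-5-(prop-2-en-1-yl)cyclopentan-1-one | C=CC[C@@H]1C(=O)[C@@](OC)(C(=O)C(OC)=CN(C)C)[C@H](c2ccc(OC)c(OC)c2)[C@H]1C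
F4 | step 10 | (1S,2R,5S,6R,7S)-7-(3,4-dimethoxyphenyl)-1,3-dimethoxy-6-methyl-8-oxo-5-(prop-2-en-1-yl)bicyclo[3.2.1]oct-3-en-2-yl methanesulfonate | C=CC[C@]12C=C(OC)[C@@H](OS(C)(=O)=O)[C@](OC)(C1=O)[C@H](c1ccc(OC)c(OC)c1)[C@H]2C
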